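**Strategy.** Germacrane numbering is used (furanone ring = O/C1/C2/C3/C4; butenolide = C6/C7/C11/C12/O; C13 = CH2OAc). Everything rests on cutting the furanone O–C1 bond: the 1,4-oxygen bridge is the cycloisomer of a ten-membered C1≡C2–C3(=O)–C4(OH) ynone, and the C5=C6 enol-lactone alkene is a latent vinylogous aldol (C5–OAc, C6–H). In one pot, gold-catalysed transannular 5-endo-dig attack of the C4 hydroxyl on C1 closes the furanone as the last ring, and DBU then expels acetate to give the ring-locked C5=C6 alkene. The precursor is a butenolide-fused cyclodecynone carrying C4–OH and C5–OAc, assembled by carbomagnesiation/carboxylation, vinylogous aldol and Nozaki–Hiyama–Kishi alkynylation.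

Key step: step 21

Remarks on the chemistry:
- Assumption: methyl (R)-2-methyloxirane-2-carboxylate (21) and 4-[(tert-butyldimethylsilyl)oxy]but-2-yn-1-ol (10) are taken as catalogue chemicals.
- C8 and C10 are S throughout. C4 keeps the spatial arrangement of aldehyde 24; only its CIP letter changes with its neighbours.
- C5 and C6 (and C3 in 30) are carried as epimer mixtures; all three centres become sp2 by step 21.

Step 1
Reactants: 1 (R)-4-benzyl-3-propanoyloxazolidin-2-one; 2 2,3-dibromoprop-1-ene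
Product: 4 (R)-4-benzyl-3-[(S)-4-bromo-2-methylpent-4-enoyl]oxazolidin-2-one, via sodium Z-enolate 3 (not isolated)
Conditions: NaHMDS, THF, −78 °C; then 2, −78 → −40 °C
Reagents that add atoms: none
Why: Evans asymmetric alkylation, in which the chelated Z-enolate is attacked by the allylic bromide on the face opposite the benzyl group, should set C10 as S.

Step 2
Reactants: 4
Product: 5 (S)-4-bromo-2-methylpent-4-en-1-ol
Conditions: LiBH4, MeOH (1 equiv), Et2O, 0 °C
Reagents that add atoms: none
Why: Reductive cleavage of the auxiliary at the exocyclic imide carbonyl should leave the stereocentre and the vinyl bromide untouched.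

Step 3
Reactants: 5
Product: 6 (S)-4-bromo-2-methylpent-4-enal
Conditions: Dess–Martin periodinane, NaHCO3, CH2Cl2, 0 °C → rt
Reagents that add atoms: none
Why: Buffered Dess–Martin oxidation should give the α-branched aldehyde without epimerisation; it is used at once.

Step 4
Reactants: 6
Product: 7 (S)-5-bromo-3-methylhex-5-en-1-yne
Conditions: dimethyl (1-diazo-2-oxopropyl)phosphonate, K2CO3, MeOH, 0 °C → rt
Reagents that add atoms: dimethyl (1-diazo-2-oxopropyl)phosphonate, COP(=O)(OC)C(=[N+]=[N-])C(C)=O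
Why: Ohira–Bestmann (Seyferth–Gilbert) homologation turns CHO into C1≡C2–H under mild base that should neither epimerise C10 nor touch the vinyl bromide.

Step 5
Reactants: 7
Product: 9 (S)-(5-bromo-3-methylhex-5-en-1-yn-1-yl)trimethylsilane, via alkynylmagnesium bromide 8 (not isolated)
Conditions: EtMgBr, THF, 0 → 40 °C; TMSCl, 0 °C → rt
Reagents that add atoms: chlorotrimethylsilane, C[Si](C)(C)Cl
Why: Acid–base magnesiation of the terminal alkyne (no Br/Mg exchange at the vinyl bromide) and C-silylation mask the acidic C–H so that the alkenyl Grignard of step 6 can be made.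

Step 6
Reactants: 9; 10 4-[(tert-butyldimethylsilyl)oxy]but-2-yn-1-ol
Product: 13 3-{[(tert-butyldimethylsilyl)oxy]methyl}-4-[(S)-4-methyl-6-(trimethylsilyl)hex-1-en-5-yn-2-yl]furan-2(5H)-one, via alkenylmagnesium bromide 11 (not isolated), via oxamagnesacycle 12 (not isolated)
Conditions: 9, Mg, THF, reflux; 10, EtMgBr (1 equiv), THF, 0 °C; combine, toluene/THF, 80 °C; CO2, −20 °C → rt; aq. HCl
Reagents that add atoms: carbon dioxide, O=C=O
Why: Hydroxyl-directed magnesium-mediated anti-carbomagnesiation of the propargylic alkoxide places the alkenyl group on the proximal alkyne carbon (C7) and magnesium on C11 in a five-membered chelate cis to C6, so carboxylation at C11 and acid-induced lactonisation onto the C6 hydroxyl should give the tetrasubstituted butenolide with C8 and C13 in place.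

Step 7
Reactants: 13
Product: 14 3-{[(tert-butyldimethylsilyl)oxy]methyl}-4-[(S)-3-methyl-5-(trimethylsilyl)pent-4-ynoyl]furan-2(5H)-one
Conditions: OsO4 (2 mol %), NaIO4, 2,6-lutidine, dioxane/H2O, rt
Reagents that add atoms: sodium periodate, [Na+].[O-]I(=O)(=O)=O (oxygen relayed by catalytic OsO4)
Why: Lemieux–Johnson cleavage, in which dihydroxylation should pick the electron-richer 1,1-disubstituted alkene over the ester-conjugated tetrasubstituted butenolide alkene and the silyl alkyne, gives the C8 ketone.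

Step 8
Reactants: 14
Product: 15 3-{[(tert-butyldimethylsilyl)oxy]methyl}-4-[(1S,3S)-1-hydroxy-3-methyl-5-(trimethylsilyl)pent-4-yn-1-yl]furan-2(5H)-one
Conditions: (R)-Me-CBS (0.5 equiv), catecholborane, toluene/CH2Cl2, −78 °C; MeOH
Reagents that add atoms: none
Why: Corey–Bakshi–Shibata reduction with the butenolide carbon as the large and the CH2 chain as the small group should give the S carbinol at C8 under reagent control, while catecholborane at low temperature spares lactone and alkyne.

Step 9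
Reactants: 16 4-methylfuran-2(5H)-one
Product: 19 (Z)-4-[(tert-butyldiphenylsilyl)oxy]-3-methylbut-2-enoic acid, via sodium hydroxy-enoate 17 (not isolated), via bis-silyl derivative 18 (not isolated)
Conditions: NaOH (1 equiv), H2O/MeOH, rt; evaporate; TBDPSCl, imidazole, DMF, rt; K2CO3 (cat.), MeOH/THF/H2O, 0 °C; pH 5 work-up
Reagents that add atoms: sodium hydroxide, [Na+].[OH-]; tert-butyl(chloro)diphenylsilane, CC(C)(C)[Si](Cl)(c1ccccc1)c1ccccc1
Why: Saponification keeps the ring-derived Z geometry, silylation caps both oxygens, and selective hydrolysis of the labile silyl ester leaves the Z acid with its hydroxyl blocked against relactonisation.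

Step 10
Reactants: 15; 19
Product: 20 (1S,3S)-1-[4-{[(tert-butyldimethylsilyl)oxy]methyl}-5-oxo-2,5-dihydrofuran-3-yl]-3-methyl-5-(trimethylsilyl)pent-4-yn-1-yl (Z)-4-[(tert-butyldiphenylsilyl)oxy]-3-methylbut-2-enoate
Conditions: EDC·HCl, DMAP (0.2 equiv), CH2Cl2, 0 °C → rt
Reagents that add atoms: none
Why: Steglich esterification installs the final C8 ester early so that it also serves as the C8 protecting group; low temperature and catalytic DMAP should limit Z/E isomerisation and translactonisation to O8.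

Step 11
Reactants: 21 methyl (R)-2-methyloxirane-2-carboxylate
Product: 22 methyl (R)-2,3-dihydroxy-2-methylpropanoate
Conditions: HClO4 (cat.), THF/H2O, rt
Reagents that add atoms: water, O
Why: Acid-catalysed epoxide hydrolysis of a glycidic ester should occur by attack of water at the primary carbon, so the C–O bond at the quaternary centre (future C4) is retained.

Step 12
Reactants: 22
Product: 23 methyl (R)-2-methyl-2,3-bis[(triethylsilyl)oxy]propanoate
Conditions: TESOTf, 2,6-lutidine, CH2Cl2, −78 → 0 °C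
Reagents that add atoms: triethylsilyl trifluoromethanesulfonate, CC[Si](CC)(CC)OS(=O)(=O)C(F)(F)F
Why: Silyl triflate silylation covers the primary and the hindered tertiary hydroxyl in one operation.

Step 13
Reactants: 23
Product: 24 (R)-2-methyl-2,3-bis[(triethylsilyl)oxy]propanal
Conditions: DIBAL-H, CH2Cl2, −78 °C; Rochelle salt
Reagents that add atoms: none
Why: Half-reduction of the α-alkoxy ester should stop at the aldehyde through a chelated aluminium hemiacetal, and the quaternary α-carbon cannot epimerise.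

Step 14
Reactants: 20; 24
Product: 26 vinylogous aldol adduct (20 carrying at C6 the chain C5H(OH)–C4(CH3)(OTES)–C3H2OTES; 4R; C5/C6 epimers), via lithium furanolate 25 (not isolated)
Conditions: LiHMDS, THF, −78 °C; 24, −78 °C; AcOH, −78 °C
Reagents that add atoms: none
Why: Vinylogous aldol addition, in which deprotonation at C6 gives the aromatic 2-furanolate that should attack the non-enolisable aldehyde through its γ-carbon because the α-carbon is fully substituted; the new C5 and C6 centres form as a mixture that is erased in step 21.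

Step 15
Reactants: 26
Product: 27 C5 acetate of 26
Conditions: Ac2O, DMAP (cat.), pyridine, 0 °C → rt
Reagents that add atoms: acetic anhydride, CC(=O)OC(C)=O
Why: Acylation makes the C5 oxygen a leaving group for the later E1cB step and blocks retro-aldol, while pyridine/DMAP should be too weak a base to trigger elimination.

Step 16
Reactants: 27
Product: 28 iodoalkyne (27 with C2–I in place of C2–SiMe3)
Conditions: N-iodosuccinimide, AgNO3 (10 mol %), acetone, rt, dark
Reagents that add atoms: N-iodosuccinimide, O=C1CCC(=O)N1I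
Why: Silver-catalysed iododesilylation of the alkynylsilane should give the 1-iodoalkyne needed for chromium insertion without touching silyl ethers or esters.

Step 17
Reactants: 28
Product: 29 C3 aldehyde (28 with C3H2OTES oxidised to CHO; 4S)
Conditions: (COCl)2, DMSO, CH2Cl2, −78 → −40 °C; Et3N, −78 → 0 °C
Reagents that add atoms: none
Why: Swern conditions oxidise a primary triethylsilyl ether directly to the aldehyde while tertiary TES, TBS and TBDPS ethers should survive, so C3 is unveiled without a separate deprotection.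

Step 18
Reactants: 29
Product: 30 macrocyclic propargylic alcohol: 5-acetoxy-3-hydroxy-4-(triethylsilyloxy)-13-(tert-butyldimethylsilyloxy)-8-[(Z)-4-(tert-butyldiphenylsilyloxy)-3-methylbut-2-enoyloxy]germacr-7(11)-en-1-yn-12,6-olide (C3/C5/C6 epimers)
Conditions: CrCl2 (8 equiv), NiCl2 (cat.), THF, 0.002 M, slow addition, rt
Reagents that add atoms: none
Why: Intramolecular Nozaki–Hiyama–Kishi alkynylation, in which the alkynylchromium formed from the C–I bond should add to the aldehyde in the presence of lactone, esters and acetate, closes the ten-membered ring at C2–C3 under high dilution.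

Step 19
Reactants: 30
Product: 31 macrocyclic ynone (3-oxo analogue of 30; 4S)
Conditions: Dess–Martin periodinane, NaHCO3, CH2Cl2, 0 °C
Reagents that add atoms: none
Why: Dess–Martin oxidation of the propargylic alcohol gives the ynone and removes the C3 stereocentre; C4 is still silylated, so no cyclisation should occur yet.

Step 20
Reactants: 31
Product: 32 hydroxy-ynone: 5-acetoxy-4,13-dihydroxy-3-oxo-8-[(Z)-4-(tert-butyldiphenylsilyloxy)-3-methylbut-2-enoyloxy]germacr-7(11)-en-1-yn-12,6-olide
Conditions: aq. HF (48 %), MeCN, 0 °C → rt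
Reagents that add atoms: none
Why: Acidic fluoride should cleave the tertiary TES and the primary allylic TBS ether but not the TBDPS ether, freeing the C4 hydroxyl under non-basic conditions in which an α′-hydroxy ynone is not expected to cyclise.

Step 21
Reactants: 32
Product: 34 (4S,8S,10S,5E)-1,4-epoxy-13-hydroxy-3-oxo-8-[(Z)-4-(tert-butyldiphenylsilyloxy)-3-methylbut-2-enoyloxy]germacra-1,5,7(11)-trien-12,6-olide, via furanone acetate 33 (not isolated)
Conditions: (Ph3P)AuNTf2 (5 mol %), CH2Cl2, rt; then DBU (3 equiv), 0 °C → rt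
Reagents that add atoms: none
Why: The cationic gold(I) catalyst coordinates the bent C1≡C2 bond and the C4 hydroxyl attacks C1 (anti-oxyauration, then protodeauration) to give the 3(2H)-furanone; the closest known reaction is the π-acid-catalysed cycloisomerisation of α′-hydroxy ynones to 3(2H)-furanones, here run transannularly. The furanone ring (O, C1, C2, C3, C4) closes in the 5-endo-dig mode and thereby lays the oxygen bridge across the ten-membered carbocycle. DBU then deprotonates C6, the γ-position of the butenolide, and the 2-furanolate expels the C5 acetate (vinylogous E1cB) to give the C5=C6 enol-lactone alkene. No new stereocentre is formed: C4 comes from aldehyde 24 with retention because its C–O bond is never broken, and the C5/C6 epimer mixture converges. The step needs O- rather than C-attack on the ynone and E geometry at C5=C6; running the gold stage first should consume the ynone before any C6 carbanion exists, and the oxygen bridge already in place forces C4 and C7 cis on the new alkene. The C13 hydroxyl is left free on purpose, since an oxide on C13 cannot leave from the furanolate whereas an acetate could.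

Step 22
Reactants: 34
Product: 35 13-acetate of 34
Conditions: Ac2O, pyridine, DMAP (cat.), CH2Cl2, 0 °C
Reagents that add atoms: acetic anhydride, CC(=O)OC(C)=O
Why: Acetylation of the only free hydroxyl (C13) should be clean.

Step 23
Reactants: 35
Product: 36 (4S,8S,10S,5E)-13-acetoxy-1,4-epoxy-8-[(Z)-4-hydroxy-3-methylbut-2-enoyloxy]-3-oxogermacra-1,5,7(11)-trien-12,6-olide (CNP0269057.1)
Conditions: HF·pyridine, pyridine, THF, 0 °C → rt
Reagents that add atoms: none
Why: Buffered HF·pyridine should remove the primary TBDPS ether under acidic conditions that avoid alkoxide-induced lactonisation of the Z-hydroxy enoate and acetate migration.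

**Compound list**

1 | (R)-4-benzyl-3-propanoyloxazolidin-2-one | CCC(=O)N1[C@H](Cc2ccccc2)COC1=O | starting material
2 | 2,3-dibromoprop-1-ene | C=C(Br)CBr | starting material
3 | sodium Z-enolate of 1 | C/C=C(\[O-])N1[C@H](Cc2ccccc2)COC1=O.[Na+] | intermediate
4 | (R)-4-benzyl-3-[(S)-4-bromo-2-methylpent-4-enoyl]oxazolidin-2-one | C=C(Br)C[C@H](C)C(=O)N1[C@H](Cc2ccccc2)COC1=O | intermediate
5 | (S)-4-bromo-2-methylpent-4-en-1-ol | C=C(Br)C[C@H](C)CO | intermediate
6 | (S)-4-bromo-2-methylpent-4-enal | C=C(Br)C[C@H](C)C=O | intermediate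
7 | (S)-5-bromo-3-methylhex-5-en-1-yne | C=C(Br)C[C@H](C)C#C | intermediate
8 | alkynylmagnesium bromide of 7 | C=C(Br)C[C@H](C)C#C[Mg]Br | intermediate
9 | (S)-(5-bromo-3-methylhex-5-en-1-yn-1-yl)trimethylsilane | C=C(Br)C[C@H](C)C#C[Si](C)(C)C | intermediate
10 | 4-[(tert-butyldimethylsilyl)oxy]but-2-yn-1-ol | OCC#CCO[Si](C)(C)C(C)(C)C | starting material
11 | [(S)-4-methyl-6-(trimethylsilyl)hex-1-en-5-yn-2-yl]magnesium bromide | C=C([Mg]Br)C[C@H](C)C#C[Si](C)(C)C | intermediate
12 | oxamagnesacycle (2,5-dihydro-1,2-oxamagnesole from anti-carbomagnesiation; Mg on C11, alkenyl on C7) | C=C(C[C@H](C)C#C[Si](C)(C)C)C1=C(CO[Si](C)(C)C(C)(C)C)[Mg]OC1 | intermediate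
13 | 3-{[(tert-butyldimethylsilyl)oxy]methyl}-4-[(S)-4-methyl-6-(trimethylsilyl)hex-1-en-5-yn-2-yl]furan-2(5H)-one | O=C1OCC(C(=C)C[C@H](C)C#C[Si](C)(C)C)=C1CO[Si](C)(C)C(C)(C)C | intermediate
14 | 3-{[(tert-butyldimethylsilyl)oxy]methyl}-4-[(S)-3-methyl-5-(trimethylsilyl)pent-4-ynoyl]furan-2(5H)-one | O=C1OCC(C(=O)C[C@H](C)C#C[Si](C)(C)C)=C1CO[Si](C)(C)C(C)(C)C | intermediate
15 | 3-{[(tert-butyldimethylsilyl)oxy]methyl}-4-[(1S,3S)-1-hydroxy-3-methyl-5-(trimethylsilyl)pent-4-yn-1-yl]furan-2(5H)-one | O=C1OCC([C@@H](O)C[C@H](C)C#C[Si](C)(C)C)=C1CO[Si](C)(C)C(C)(C)C | intermediate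
16 | 4-methylfuran-2(5H)-one | CC1=CC(=O)OC1 | starting material
17 | sodium (Z)-4-hydroxy-3-methylbut-2-enoate | [Na+].[O-]C(=O)/C=C(/C)CO | intermediate
18 | tert-butyldiphenylsilyl (Z)-4-[(tert-butyldiphenylsilyl)oxy]-3-methylbut-2-enoate | CC(C)(C)[Si](c1ccccc1)(c1ccccc1)OC(=O)/C=C(/C)CO[Si](c1ccccc1)(c1ccccc1)C(C)(C)C | intermediate
19 | (Z)-4-[(tert-butyldiphenylsilyl)oxy]-3-methylbut-2-enoic acid | OC(=O)/C=C(/C)CO[Si](c1ccccc1)(c1ccccc1)C(C)(C)C | intermediate
20 | (1S,3S)-1-[4-{[(tert-butyldimethylsilyl)oxy]methyl}-5-oxo-2,5-dihydrofuran-3-yl]-3-methyl-5-(trimethylsilyl)pent-4-yn-1-yl (Z)-4-[(tert-butyldiphenylsilyl)oxy]-3-methylbut-2-enoate | O=C1OCC([C@@H](OC(=O)/C=C(/C)CO[Si](c2ccccc2)(c2ccccc2)C(C)(C)C)C[C@H](C)C#C[Si](C)(C)C)=C1CO[Si](C)(C)C(C)(C)C | intermediate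
21 | methyl (R)-2-methyloxirane-2-carboxylate | COC(=O)[C@@]1(C)CO1 | starting material
22 | methyl (R)-2,3-dihydroxy-2-methylpropanoate | COC(=O)[C@](CO)(C)O | intermediate
23 | methyl (R)-2-methyl-2,3-bis[(triethylsilyl)oxy]propanoate | COC(=O)[C@](CO[Si](CC)(CC)CC)(C)O[Si](CC)(CC)CC | intermediate
24 | (R)-2-methyl-2,3-bis[(triethylsilyl)oxy]propanal | O=C[C@](CO[Si](CC)(CC)CC)(C)O[Si](CC)(CC)CC | intermediate
25 | lithium 2-furanolate (dienolate) of 20 | [Li+].[O-]c1occ([C@@H](OC(=O)/C=C(/C)CO[Si](c2ccccc2)(c2ccccc2)C(C)(C)C)C[C@H](C)C#C[Si](C)(C)C)c1CO[Si](C)(C)C(C)(C)C | intermediate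
26 | vinylogous aldol adduct (C5–OH, C4–OTES, C3H2–OTES on C6 of butenolide 20; 4R; C5/C6 epimers) | O=C1OC(C(O)[C@](CO[Si](CC)(CC)CC)(C)O[Si](CC)(CC)CC)C([C@@H](OC(=O)/C=C(/C)CO[Si](c2ccccc2)(c2ccccc2)C(C)(C)C)C[C@H](C)C#C[Si](C)(C)C)=C1CO[Si](C)(C)C(C)(C)C | intermediate
27 | C5 acetate of 26 | O=C1OC(C(OC(C)=O)[C@](CO[Si](CC)(CC)CC)(C)O[Si](CC)(CC)CC)C([C@@H](OC(=O)/C=C(/C)CO[Si](c2ccccc2)(c2ccccc2)C(C)(C)C)C[C@H](C)C#C[Si](C)(C)C)=C1CO[Si](C)(C)C(C)(C)C | intermediate
28 | iodoalkyne (27 with C2–I) | O=C1OC(C(OC(C)=O)[C@](CO[Si](CC)(CC)CC)(C)O[Si](CC)(CC)CC)C([C@@H](OC(=O)/C=C(/C)CO[Si](c2ccccc2)(c2ccccc2)C(C)(C)C)C[C@H](C)C#CI)=C1CO[Si](C)(C)C(C)(C)C | intermediate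
29 | C3 aldehyde of 28 (4S) | O=C1OC(C(OC(C)=O)[C@](C=O)(C)O[Si](CC)(CC)CC)C([C@@H](OC(=O)/C=C(/C)CO[Si](c2ccccc2)(c2ccccc2)C(C)(C)C)C[C@H](C)C#CI)=C1CO[Si](C)(C)C(C)(C)C | intermediate
30 | macrocyclic propargylic alcohol (5-acetoxy-3-hydroxy-4-OTES-13-OTBS-8-acyloxy-germacr-7(11)-en-1-yn-12,6-olide; C3/C5/C6 epimers) | O=C1OC2C(OC(C)=O)[C@](C)(O[Si](CC)(CC)CC)C(O)C#C[C@@H](C)C[C@H](OC(=O)/C=C(/C)CO[Si](c3ccccc3)(c3ccccc3)C(C)(C)C)C2=C1CO[Si](C)(C)C(C)(C)C | intermediate
31 | macrocyclic ynone (3-oxo analogue of 30) | O=C1OC2C(OC(C)=O)[C@](C)(O[Si](CC)(CC)CC)C(=O)C#C[C@@H](C)C[C@H](OC(=O)/C=C(/C)CO[Si](c3ccccc3)(c3ccccc3)C(C)(C)C)C2=C1CO[Si](C)(C)C(C)(C)C | intermediate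
32 | hydroxy-ynone (5-acetoxy-4,13-dihydroxy-3-oxo-8-acyloxy-germacr-7(11)-en-1-yn-12,6-olide) | O=C1OC2C(OC(C)=O)[C@](C)(O)C(=O)C#C[C@@H](C)C[C@H](OC(=O)/C=C(/C)CO[Si](c3ccccc3)(c3ccccc3)C(C)(C)C)C2=C1CO | intermediate
33 | furanone acetate (5-acetoxy-1,4-epoxy-13-hydroxy-3-oxo-8-acyloxy-germacra-1,7(11)-dien-12,6-olide) | O=C1OC2C(OC(C)=O)[C@]3(C)OC(=CC3=O)[C@@H](C)C[C@H](OC(=O)/C=C(/C)CO[Si](c4ccccc4)(c4ccccc4)C(C)(C)C)C2=C1CO | intermediate
34 | (4S,8S,10S,5E)-1,4-epoxy-13-hydroxy-3-oxo-8-[(Z)-4-(tert-butyldiphenylsilyloxy)-3-methylbut-2-enoyloxy]germacra-1,5,7(11)-trien-12,6-olide | OCC1=C2/C(=C\[C@]3(C)OC(=CC3=O)[C@@H](C)C[C@@H]2OC(=O)/C=C(/C)CO[Si](c4ccccc4)(c4ccccc4)C(C)(C)C)OC1=O | intermediate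
35 | 13-acetate of 34 | CC(=O)OCC1=C2/C(=C\[C@]3(C)OC(=CC3=O)[C@@H](C)C[C@@H]2OC(=O)/C=C(/C)CO[Si](c4ccccc4)(c4ccccc4)C(C)(C)C)OC1=O | intermediate
36 | (4S,8S,10S,5E)-13-acetoxy-1,4-epoxy-8-[(Z)-4-hydroxy-3-methylbut-2-enoyloxy]-3-oxogermacra-1,5,7(11)-trien-12,6-olide (CNP0269057.1) | CC(=O)OCC1=C2/C(=C\[C@]3(C)OC(=CC3=O)[C@@H](C)C[C@@H]2OC(=O)/C=C(/C)CO)OC1=O | target

**Step count.** Total: 23 steps. Longest linear sequence: 19 steps (steps 1–8, 10, 14–23).

**Steps most likely to fail**

Step 18. The chromium-mediated closure may be outrun by intermolecular coupling or by reduction of the iodoalkyne, because the ring being formed is a strained cyclodecyne and the aldehyde is neopentyl-like. The fallback closes the same C2–C3 bond by palladium/copper acyl–alkyne coupling, which delivers the ynone directly. It sets out from acetate 27: Swern oxidation of the primary TES ether would give the aldehyde that keeps the silyl alkyne F5; Pinnick oxidation (NaClO2, NaH2PO4, 2-methylbut-2-ene) would give the carboxylic acid F6; silver-nitrate-catalysed protiodesilylation in aqueous acetone would give the terminal alkyne acid F7; the Ghosez reagent would convert it into the acid chloride F8, which is not isolated but added slowly to PdCl2(PPh3)2/CuI/Et3N in THF at high dilution (intramolecular acyl Sonogashira coupling). The fallback comes back to the route at ynone 31.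

Step 6. The hindered 1,1-disubstituted alkenyl Grignard may add too slowly to the propargylic alkoxide, so that protonolysis or loss of silyloxide to an allene takes over. The fallback makes the C7–C8 bond by cross-coupling. It sets out from alkynol 10: methyl chloroformate/pyridine would give 4-[(tert-butyldimethylsilyl)oxy]but-2-yn-1-yl methyl carbonate F1; palladium-catalysed carbonylation (Pd(OAc)2, PPh3, CO, MeOH, 50 °C; SN2′) would give methyl 2-{[(tert-butyldimethylsilyl)oxy]methyl}buta-2,3-dienoate F2; iodolactonisation (I2, MeCN/H2O) would give 3-{[(tert-butyldimethylsilyl)oxy]methyl}-4-iodofuran-2(5H)-one F3; Negishi coupling (Pd(PPh3)4, THF) with the alkenylzinc bromide F4, made from bromide 9 by Br/Li exchange with t-BuLi at −78 °C and ZnBr2, would come back to the route at butenolide 13.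

Step 21. The gold stage may stall or give hydration of the ynone, and a C6 carbanion formed too early could attack C1 across the ring instead of expelling acetate. The fallback closes the furanone by amine addition–elimination and isolates the intermediate. It sets out from hydroxy-ynone 32: diethylamine in EtOH/CH2Cl2 at 0 °C would add to C1 and give the β-(diethylamino)enone F9; aqueous acetic acid in THF would then let the C4 hydroxyl displace the amine at C1 to give furanone acetate 33, now isolated; DBU in CH2Cl2 would eliminate acetic acid, and the fallback comes back to the route at 34.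

**Further compounds**

F1 | step 6 | 4-[(tert-butyldimethylsilyl)oxy]but-2-yn-1-yl methyl carbonate | COC(=O)OCC#CCO[Si](C)(C)C(C)(C)C
F2 | step 6 | methyl 2-{[(tert-butyldimethylsilyl)oxy]methyl}buta-2,3-dienoate | C=C=C(CO[Si](C)(C)C(C)(C)C)C(=O)OC
F3 | step 6 | 3-{[(tert-butyldimethylsilyl)oxy]methyl}-4-iodofuran-2(5H)-one | O=C1OCC(I)=C1CO[Si](C)(C)C(C)(C)C
F4 | step 6 | [(S)-4-methyl-6-(trimethylsilyl)hex-1-en-5-yn-2-yl]zinc bromide | C=C([Zn]Br)C[C@H](C)C#C[Si](C)(C)C
F5 | step 18 | C3 aldehyde of 27 (silyl alkyne retained) | O=C1OC(C(OC(C)=O)[C@](C=O)(C)O[Si](CC)(CC)CC)C([C@@H](OC(=O)/C=C(/C)CO[Si](c2ccccc2)(c2ccccc2)C(C)(C)C)C[C@H](C)C#C[Si](C)(C)C)=C1CO[Si](C)(C)C(C)(C)C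
F6 | step 18 | C3 carboxylic acid | O=C1OC(C(OC(C)=O)[C@](C(=O)O)(C)O[Si](CC)(CC)CC)C([C@@H](OC(=O)/C=C(/C)CO[Si](c2ccccc2)(c2ccccc2)C(C)(C)C)C[C@H](C)C#C[Si](C)(C)C)=C1CO[Si](C)(C)C(C)(C)C
F7 | step 18 | terminal alkyne acid | O=C1OC(C(OC(C)=O)[C@](C(=O)O)(C)O[Si](CC)(CC)CC)C([C@@H](OC(=O)/C=C(/C)CO[Si](c2ccccc2)(c2ccccc2)C(C)(C)C)C[C@H](C)C#C)=C1CO[Si](C)(C)C(C)(C)C
F8 | step 18 | terminal alkyne acid chloride | O=C1OC(C(OC(C)=O)[C@](C(Cl)=O)(C)O[Si](CC)(CC)CC)C([C@@H](OC(=O)/C=C(/C)CO[Si](c2ccccc2)(c2ccccc2)C(C)(C)C)C[C@H](C)C#C)=C1CO[Si](C)(C)C(C)(C)C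
F9 | step 21 | β-(diethylamino)enone from 32 (amine on C1) | O=C1OC2C(OC(C)=O)[C@](C)(O)C(=O)C=C(N(CC)CC)[C@@H](C)C[C@H](OC(=O)/C=C(/C)CO[Si](c3ccccc3)(c3ccccc3)C(C)(C)C)C2=C1CO
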